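**Numbering.** Lactone: C2(CH3)–C3(=O)–O–C4H–C5H2–C6H. Carbocycle: C6–C7–…–C17–C4, with the epoxide at C9–C10, the hydroperoxide on C13, the alkene at C14=C15 and the carbinol at C17. These locants are used in all descriptions below.

## Analysis of the target

The target is a 14-membered carbocycle bridged across C4–C5–C6 by a six-membered lactone. It carries a trans trisubstituted epoxide (C9–C10), a tertiary allylic hydroperoxide (C13, next to the E alkene C14=C15) and a tertiary alcohol (C17). The seven stereocentres are 2S, 4R, 6R, 9S, 10S, 13S and 17S. In the lactone the three substituents are all equatorial: the C2 methyl is trans to the C6 chain, and the C6 and C4 substituents are cis. C4 and C17 are a vicinal oxygenated pair, whereas C9/C10 and C13 are remote and cannot be set by relay from the lactone. The hydroperoxide does not tolerate reductants, metals or strong base, the epoxide does not tolerate acid, and the lactone opens in base and epimerises at C2. The difficulties are the 14-membered ring closure next to these groups, the independent control of the remote centres, and the late introduction of the O–O bond. The strategy rests on reading the ring O–C3–C2–C6–C5–C4 as a reduced 5,6-dihydropyran-2-one whose carbinol carbon C4 bears the quaternary C17. C4 can therefore be an aldehyde carbon, and C5–C6–C2–C3 (with the C2 methyl) a four-carbon diene.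

## Retrosynthetic reasoning

**38 ⇒ 37.** The C13–O bond is cut and the alkene returned from C14=C15 to C13=C14. The hydroperoxide survives none of the earlier chemistry, so a Schenck ene reaction on 37 is placed last. It has to add oxygen at C13 with hydrogen abstraction from C15.

**37 ⇒ 36 ⇒ 35.** The ring is opened at C11–C12. This is the only ring bond that lies between a carbon that can carry a stabilised carbanion (C12, allylic, as a sulfone) and a primary carbon (C11), and it is remote from every stereocentre. The forward reaction is an intramolecular sulfone alkylation to 36, followed by reductive removal of the sulfonyl group.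

**35 ⇒ 34 ⇒ 33.** The epoxide is cut back to the allylic alcohol 33. After ring closure no handle would distinguish C9=C10 from C13=C14, so the epoxide is set before cyclisation by Sharpless epoxidation of the C11 alcohol. The same alcohol then becomes the leaving group.

**33 ⇒ 32 ⇒ 29 ⇒ 28 ⇒ 26.** These are functional-group changes only. The C12 silyl ether is exchanged for the sulfone, the C11 silyl ether is removed, and the C17 benzoate is taken off at the one stage (26) where the lactone can be opened and re-closed without risk to an epoxide.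

**26 ⇒ 24.** The C6–H and C2–H bonds are cut, giving the tetrasubstituted unsaturated lactone 24. Hydride adds to C6 anti to the C4 substituent, which places the C7 chain cis to it. C2 then settles in the equatorial position under base. Adding the chain as a nucleophile to a C6-unsubstituted enoate would give the wrong (trans) isomer, which is why coupling comes before reduction.

**24 ⇒ 15 + 23.** The C6–C7 bond is cut between an enol triflate and the Grignard reagent 23 (from bromide 22). The forward reaction is an iron-catalysed cross-coupling, fast enough to spare the lactone and the benzoate.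

**15 ⇒ 14 ⇒ 13.** The triflate comes from the β-keto lactone 14, and this from the methyl enol ether 13. The methoxy group of 13 marks C6 for the coupling.

**13 ⇒ 8 + 11 (key disconnection).** C4–C5 and the ring O–C3 bond are cut together. This gives the α-quaternary aldehyde 8, which has no α-hydrogen, and the diene 11, which already carries the C2 methyl. One operation builds the lactone ring and sets C4.

**8 ⇒ 7 ⇒ 6 ⇒ 5 ⇒ 1.** The aldehyde comes from glycol cleavage of 7. The C17–O bond of 7 comes from opening epoxy alcohol 6 at the tertiary carbon with inversion. 6 comes from Sharpless epoxidation of 5, and 5 from geraniol 1 by allylic oxidation of the remote E methyl group (which becomes C12).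

**11 ⇒ 10 ⇒ 9 and 22 ⇒ 21 ⇒ 20 ⇒ 19 ⇒ 17 ⇒ 16.** The diene is the silyl dienolate of the methyl enol ether of 9. The C7–C11 bromide comes from alkyne 16 by syn carbometalation, which fixes the E geometry needed for the second Sharpless step.

## Alternatives that were turned down

**Alternative 1:** The disconnection is C5–C6. In the forward step a tin hydride radical chain converts the iodide A1, a 16-membered macrolactone, into a primary C5 radical. This adds across the ring to C6 of the E enoate and closes the 14-membered carbocycle and the δ-lactone at once, giving A2 (the same compound as 37).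
- For it: one step makes both rings, the macrolactone precursor is easier to close than a 14-membered carbocycle, and the linear precursor is short. On ring-forming economy it is clearly stronger than the chosen route.
- Against it: C6 and C2 are both created in the radical step. C6 is set by the conformation of a flexible 16-membered ring and C2 by hydrogen transfer to an α-carbonyl radical, so neither has a dependable control element. The β-acyloxy radical can also be reduced before it cyclises or undergo acyloxy shift.
- Comparison: the chosen route is longer, but it sets C4 by a catalyst, C6 by the stereoelectronics of a six-membered ring, and C2 by thermodynamics.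

**Alternative 2:** The disconnection is the C4–O lactone bond together with both epoxides. In the forward step a titanium–tartrate epoxidation converts both allylic alcohols of diol A3 in one pot into the bis-epoxide A4. Its C4–C17 epoxide is later opened at C4 by the carboxyl group to give the lactone and the C17 carbinol.
- For it: C4, C17, C9 and C10 all come from one highly reliable reagent-controlled reaction, and C2/C6 come from the chiral pool. For the C4/C17 pair this is more secure than a catalyst-controlled addition to a hindered aldehyde.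
- Against it: A4 ends in two nearly identical primary epoxy alcohols that must be told apart. The C12–C16 segment is still missing, and two sp3–sp3 bonds next to epoxides plus the macrocyclisation remain.
- Comparison: the chosen route has a less certain C4 step, but its chain termini are differentiated from the start and all ring carbons except C7–C11 are present at the key step.

**Alternative 3:** The disconnections are C6–C7 and C2–CH3 on an acyclic chain. In the forward step a copper–ferrocenyl diphosphine catalyst adds the Grignard reagent A6 to C6 of the E thioenoate A5, and the magnesium enolate is methylated at C2 to give A7.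
- For it: C6 is set by a chiral catalyst independent of any ring, two large fragments are joined convergently, and the demethylation/triflate/reduction sequence of the chosen route is avoided. It is stronger on step economy around C6, and on C4/C17 (one dihydroxylation).
- Against it: methylation of an acyclic enolate gives little control at C2. Since C2 would be corrected later in the lactone anyway, the three-component feature adds little. The catalyst must also cope with a large functionalised Grignard reagent and a nearby C4 stereocentre, and lactone and macrocycle are still to be made.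
- Comparison: the chosen route needs no chiral catalyst for C6 or C2 (both follow from C4 through the ring), and it forms C4–C5 and O–C3 together.

Key step: step 10

**Assumption.** (R)-BINOL is taken as the ligand enantiomer whose titanium complex directs the diene to the Re face of the aldehyde of 8, as it does in related titanium–BINOL carbonyl additions. If the sense is opposite, (S)-BINOL is used and nothing else changes.

## Route

Step 1
Reactants: 1 geraniol
Product: 2 geranyl acetate
Conditions: Ac2O, Et3N, DMAP (cat.), CH2Cl2, 0 °C → rt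
Reagents that add atoms: acetic anhydride, CC(=O)OC(C)=O
Why: Acylation of the primary allylic alcohol; the acetate protects C1 and deactivates the proximal alkene for the next step.

Step 2
Reactants: 2 geranyl acetate
Product: 3 (2E,6E)-8-hydroxy-3,7-dimethylocta-2,6-dien-1-yl acetate
Conditions: SeO2 (0.1 equiv), salicylic acid (0.1 equiv), t-BuOOH (70% aq.), CH2Cl2, rt
Reagents that add atoms: tert-butyl hydroperoxide, CC(C)(C)OO (terminal oxygen source, relayed by SeO2, O=[Se]=O)
Why: Riley allylic oxidation (ene reaction, then [2,3]-sigmatropic shift) should hydroxylate the E methyl group of the electron-richer terminal alkene; this carbon becomes C12.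

Step 3
Reactants: 3 (2E,6E)-8-hydroxy-3,7-dimethylocta-2,6-dien-1-yl acetate
Product: 4 (2E,6E)-8-(tert-butyldimethylsilyloxy)-3,7-dimethylocta-2,6-dien-1-yl acetate
Conditions: TBSCl, imidazole, DMF, rt
Reagents that add atoms: tert-butyldimethylsilyl chloride, CC(C)(C)[Si](C)(C)Cl
Why: Silylation of the primary alcohol; the TBS ether is stable to everything up to step 21.

Step 4
Reactants: 4 (2E,6E)-8-(tert-butyldimethylsilyloxy)-3,7-dimethylocta-2,6-dien-1-yl acetate
Product: 5 (2E,6E)-8-(tert-butyldimethylsilyloxy)-3,7-dimethylocta-2,6-dien-1-ol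
Conditions: K2CO3, MeOH, rt
Reagents that add atoms: none
Why: Transesterification removes the acetate and leaves the silyl ether untouched.

Step 5
Reactants: 5 (2E,6E)-8-(tert-butyldimethylsilyloxy)-3,7-dimethylocta-2,6-dien-1-ol
Product: 6 [(2R,3R)-3-[(3E)-5-(tert-butyldimethylsilyloxy)-4-methylpent-3-en-1-yl]-3-methyloxiran-2-yl]methanol
Conditions: Ti(OiPr)4 (10 mol%), D-(−)-diethyl tartrate (12 mol%), t-BuOOH (anhydrous), 4 Å MS, CH2Cl2, −20 °C
Reagents that add atoms: tert-butyl hydroperoxide, CC(C)(C)OO
Why: Sharpless asymmetric epoxidation; only the alkene with a free allylic hydroxyl reacts, and the D-tartrate should give the 2R,3R epoxide.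

Step 6
Reactants: 6 [(2R,3R)-3-[(3E)-5-(tert-butyldimethylsilyloxy)-4-methylpent-3-en-1-yl]-3-methyloxiran-2-yl]methanol
Product: 7 (2R,3S,6E)-8-(tert-butyldimethylsilyloxy)-1,2-dihydroxy-3,7-dimethyloct-6-en-3-yl benzoate
Conditions: Ti(OiPr)4 (1.5 equiv), PhCO2H (1.5 equiv), CH2Cl2, rt
Reagents that add atoms: benzoic acid, OC(=O)c1ccccc1
Why: Titanium-mediated opening of a 2,3-epoxy alcohol: the metal binds the alkoxide and the epoxide oxygen, and benzoate attacks C3 (the carbon that best carries positive charge) from the back. Inversion should set the future C17 as S.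

Step 7
Reactants: 7 (2R,3S,6E)-8-(tert-butyldimethylsilyloxy)-1,2-dihydroxy-3,7-dimethyloct-6-en-3-yl benzoate
Product: 8 (2S,5E)-7-(tert-butyldimethylsilyloxy)-2,6-dimethyl-1-oxohept-5-en-2-yl benzoate (the C4 aldehyde)
Conditions: NaIO4, THF/pH 7 buffer, 0 °C
Reagents that add atoms: none
Why: Malaprade glycol cleavage of the 1,2-diol; the aldehyde has no α-hydrogen, so the quaternary centre cannot epimerise.

Step 8
Reactants: 9 methyl 2-methyl-3-oxobutanoate (methyl 2-methylacetoacetate)
Product: 10 methyl (2E)-3-methoxy-2-methylbut-2-enoate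
Conditions: HC(OMe)3, H2SO4 (cat.), MeOH, rt → 50 °C
Reagents that add atoms: trimethyl orthoformate, COC(OC)OC
Why: Ketalisation of the ketone followed by loss of methanol gives the conjugated methyl enol ether.

Step 9
Reactants: 10 methyl (2E)-3-methoxy-2-methylbut-2-enoate
Product: 11 1,3-dimethoxy-2-methyl-1-(trimethylsilyloxy)buta-1,3-diene (ketene acetal isomers)
Conditions: LDA, THF, −78 °C; TMSCl, −78 °C → rt
Reagents that add atoms: chlorotrimethylsilane, C[Si](C)(C)Cl
Why: γ-Deprotonation to the dienolate and O-silylation give the silyl ketene acetal diene, used directly after distillation.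

Step 10
Reactants: 8 (2S,5E)-7-(tert-butyldimethylsilyloxy)-2,6-dimethyl-1-oxohept-5-en-2-yl benzoate; 11 1,3-dimethoxy-2-methyl-1-(trimethylsilyloxy)buta-1,3-diene
Product: 13 (2S,5E)-7-(tert-butyldimethylsilyloxy)-2-[(2R)-4-methoxy-5-methyl-6-oxo-3,6-dihydro-2H-pyran-2-yl]-6-methylhept-5-en-2-yl benzoate, via aldol silyl ether 12 (not isolated)
Conditions: Ti(OiPr)4 (20 mol%), (R)-BINOL (22 mol%), 4 Å MS, THF, 0 °C → rt; then TFA, CH2Cl2, 0 °C
Reagents that add atoms: none
Why: The titanium–BINOL complex binds the aldehyde oxygen of 8 and the CH2 terminus of 11 (C5) attacks C4, either in an asynchronous [4+2] cycloaddition or as a vinylogous Mukaiyama aldol addition that gives silyl ether 12. The closest known reaction type is the titanium–BINOL-catalysed hetero-Diels–Alder reaction of 1,3-dialkoxy-1-silyloxy dienes with aldehydes. The six-membered ring closes when the C4 oxygen attacks the ester carbon C3 with loss of methoxytrimethylsilane, a 6-exo-trig addition–elimination that the TFA treatment completes for open-chain 12. C4 is the only new stereocentre and is controlled by the catalyst, the (R)-ligand being assumed to expose the Re face and give 4R. Substrate control from C17 is weak, because a Felkin-type model must distinguish methyl from a CH2 chain, so the step depends on catalyst control. The regiochemistry (attack through the diene terminus and not through C2) follows from the ketene acetal polarisation and the C2 methyl group. Aldehyde 8 cannot enolise, and its silyl ether and benzoate are inert to the mild Lewis acid.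

Step 11
Reactants: 13 (2S,5E)-7-(tert-butyldimethylsilyloxy)-2-[(2R)-4-methoxy-5-methyl-6-oxo-3,6-dihydro-2H-pyran-2-yl]-6-methylhept-5-en-2-yl benzoate
Product: 14 (2S,5E)-7-(tert-butyldimethylsilyloxy)-2-[(2R)-4-hydroxy-5-methyl-6-oxo-3,6-dihydro-2H-pyran-2-yl]-6-methylhept-5-en-2-yl benzoate (β-keto lactone, enol form)
Conditions: LiI, pyridine, 100 °C; then cold dilute HCl
Reagents that add atoms: none
Why: SN2 O-demethylation: the methyl of the vinylogous carbonate is as activated as a methyl ester, and lithium-assisted iodide attack releases the stabilised enolate. The neutral conditions should spare the silyl ether and the tertiary benzoate.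

Step 12
Reactants: 14 (2S,5E)-7-(tert-butyldimethylsilyloxy)-2-[(2R)-4-hydroxy-5-methyl-6-oxo-3,6-dihydro-2H-pyran-2-yl]-6-methylhept-5-en-2-yl benzoate
Product: 15 (2S,5E)-7-(tert-butyldimethylsilyloxy)-6-methyl-2-[(2R)-5-methyl-6-oxo-4-(trifluoromethylsulfonyloxy)-3,6-dihydro-2H-pyran-2-yl]hept-5-en-2-yl benzoate
Conditions: Tf2O, Et3N, CH2Cl2, −78 °C
Reagents that add atoms: trifluoromethanesulfonic anhydride, O=S(=O)(OS(=O)(=O)C(F)(F)F)C(F)(F)F
Why: O-Sulfonylation of the conjugated enol gives the enol triflate of the β-keto lactone.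

Step 13
Reactants: 16 but-3-yn-1-ol
Product: 17 (but-3-yn-1-yloxy)(tert-butyl)dimethylsilane
Conditions: TBSCl, imidazole, CH2Cl2, rt
Reagents that add atoms: tert-butyldimethylsilyl chloride, CC(C)(C)[Si](C)(C)Cl
Why: Silylation protects the alcohol for the carbometalation.

Step 14
Reactants: 17 (but-3-yn-1-yloxy)(tert-butyl)dimethylsilane
Product: 19 (2E)-5-(tert-butyldimethylsilyloxy)-3-methylpent-2-en-1-ol, via alkenylalane 18 (not isolated)
Conditions: AlMe3, Cp2ZrCl2 (0.2 equiv), CH2Cl2, 0 °C → rt; then (CH2O)n, 0 °C → rt; dilute HCl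
Reagents that add atoms: trimethylaluminium, C[Al](C)C; formaldehyde (as paraformaldehyde), C=O
Why: Negishi zirconium-catalysed carboalumination adds methyl and aluminium syn across the alkyne, with methyl on the internal carbon. Hydroxymethylation of the alkenyl–aluminium bond with retention gives the E trisubstituted allylic alcohol (C9=C10, C11–OH).

Step 15
Reactants: 19 (2E)-5-(tert-butyldimethylsilyloxy)-3-methylpent-2-en-1-ol
Product: 20 (2E)-5-(tert-butyldimethylsilyloxy)-1-(tert-butyldiphenylsilyloxy)-3-methylpent-2-ene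
Conditions: TBDPSCl, imidazole, DMF, rt
Reagents that add atoms: tert-butyldiphenylsilyl chloride, CC(C)(C)[Si](Cl)(c1ccccc1)c1ccccc1
Why: Silylation of the allylic alcohol with a group that survives removal of TBS ethers.

Step 16
Reactants: 20 (2E)-5-(tert-butyldimethylsilyloxy)-1-(tert-butyldiphenylsilyloxy)-3-methylpent-2-ene
Product: 21 (3E)-5-(tert-butyldiphenylsilyloxy)-3-methylpent-3-en-1-ol
Conditions: PPTS (cat.), MeOH, rt
Reagents that add atoms: none
Why: Mild acid methanolysis cleaves the primary TBS ether much faster than the TBDPS ether.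

Step 17
Reactants: 21 (3E)-5-(tert-butyldiphenylsilyloxy)-3-methylpent-3-en-1-ol
Product: 22 [(2E)-5-bromo-3-methylpent-2-en-1-yl]oxy(tert-butyl)diphenylsilane
Conditions: CBr4, PPh3, CH2Cl2, 0 °C
Reagents that add atoms: tetrabromomethane, BrC(Br)(Br)Br
Why: Appel reaction converts the primary alcohol into the bromide without touching the alkene or the silyl ether.

Step 18
Reactants: 15 (2S,5E)-7-(tert-butyldimethylsilyloxy)-6-methyl-2-[(2R)-5-methyl-6-oxo-4-(trifluoromethylsulfonyloxy)-3,6-dihydro-2H-pyran-2-yl]hept-5-en-2-yl benzoate; 22 [(2E)-5-bromo-3-methylpent-2-en-1-yl]oxy(tert-butyl)diphenylsilane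
Product: 24 (2S,5E)-7-(tert-butyldimethylsilyloxy)-2-[(2R)-4-[(3E)-5-(tert-butyldiphenylsilyloxy)-3-methylpent-3-en-1-yl]-5-methyl-6-oxo-3,6-dihydro-2H-pyran-2-yl]-6-methylhept-5-en-2-yl benzoate, via Grignard reagent 23 (not isolated)
Conditions: 22, Mg, THF, rt; then 15, Fe(acac)3 (5 mol%), THF/NMP, −30 °C
Reagents that add atoms: none
Why: Iron-catalysed cross-coupling of an alkyl Grignard reagent with the enol triflate of a β-keto ester forms C6–C7. The coupling is much faster than addition to the lactone or the benzoate at this temperature.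

Step 19
Reactants: 24 (2S,5E)-7-(tert-butyldimethylsilyloxy)-2-[(2R)-4-[(3E)-5-(tert-butyldiphenylsilyloxy)-3-methylpent-3-en-1-yl]-5-methyl-6-oxo-3,6-dihydro-2H-pyran-2-yl]-6-methylhept-5-en-2-yl benzoate
Product: 26 (2S,5E)-7-(tert-butyldimethylsilyloxy)-2-[(2R,4R,5S)-4-[(3E)-5-(tert-butyldiphenylsilyloxy)-3-methylpent-3-en-1-yl]-5-methyl-6-oxooxan-2-yl]-6-methylhept-5-en-2-yl benzoate (2S,4R,6R,17S in target numbering), via C2-epimeric lactone 25 (not isolated)
Conditions: (IPr)CuCl [chloro(1,3-bis(2,6-diisopropylphenyl)imidazol-2-ylidene)copper] (5 mol%), NaOtBu (5 mol%), (EtO)2MeSiH, t-BuOH, toluene, rt; then DBU, toluene, 60 °C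
Reagents that add atoms: none
Why: Copper hydride conjugate reduction with a carbene ligand, a system that reaches tetrasubstituted enoates and leaves isolated alkenes alone. Hydride should add to C6 axially and anti to the C4 substituent (6R, chain cis to C4). Base then equilibrates C2 to the all-equatorial 2S lactone.

Step 20
Reactants: 26 (2S,5E)-7-(tert-butyldimethylsilyloxy)-2-[(2R,4R,5S)-4-[(3E)-5-(tert-butyldiphenylsilyloxy)-3-methylpent-3-en-1-yl]-5-methyl-6-oxooxan-2-yl]-6-methylhept-5-en-2-yl benzoate
Product: 28 (3S,4R,6R)-6-[(2S,5E)-7-(tert-butyldimethylsilyloxy)-2-hydroxy-6-methylhept-5-en-2-yl]-4-[(3E)-5-(tert-butyldiphenylsilyloxy)-3-methylpent-3-en-1-yl]-3-methyloxan-2-one, via dihydroxy methyl ester 27 (not isolated)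
Conditions: K2CO3, MeOH, rt; AcOH quench; then PPTS, toluene, 60 °C
Reagents that add atoms: none
Why: Methanolysis opens the lactone; the freed C4 hydroxyl takes over the hindered benzoyl group by 1,2-acyl migration, and it is then lost as methyl benzoate. Acid re-closes the δ-lactone (6-exo-trig) through the secondary C4 hydroxyl in preference to a seven-membered ring through C17–OH. No epoxide is present yet.

Step 21
Reactants: 28 (3S,4R,6R)-6-[(2S,5E)-7-(tert-butyldimethylsilyloxy)-2-hydroxy-6-methylhept-5-en-2-yl]-4-[(3E)-5-(tert-butyldiphenylsilyloxy)-3-methylpent-3-en-1-yl]-3-methyloxan-2-one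
Product: 29 (3S,4R,6R)-6-[(2S,5E)-2,7-dihydroxy-6-methylhept-5-en-2-yl]-4-[(3E)-5-(tert-butyldiphenylsilyloxy)-3-methylpent-3-en-1-yl]-3-methyloxan-2-one
Conditions: HF·pyridine, pyridine, THF, 0 °C
Reagents that add atoms: none
Why: Buffered fluoride desilylation removes the primary TBS ether and leaves the TBDPS ether and the lactone intact.

Step 22
Reactants: 29 (3S,4R,6R)-6-[(2S,5E)-2,7-dihydroxy-6-methylhept-5-en-2-yl]-4-[(3E)-5-(tert-butyldiphenylsilyloxy)-3-methylpent-3-en-1-yl]-3-methyloxan-2-one
Product: 32 (3S,4R,6R)-4-[(3E)-5-(tert-butyldiphenylsilyloxy)-3-methylpent-3-en-1-yl]-6-[(2S,5E)-2-hydroxy-6-methyl-7-(phenylsulfonyl)hept-5-en-2-yl]-3-methyloxan-2-one, via allylic mesylate 30 (not isolated), via allylic bromide 31 (not isolated)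
Conditions: MsCl, Et3N, THF, −40 °C; LiBr, 0 °C; then PhSO2Na, DMF, rt
Reagents that add atoms: sodium benzenesulfinate, [Na+].[O-]S(=O)c1ccccc1
Why: Sulfonylation of the primary allylic alcohol, halide exchange, and SN2 S-alkylation of the sulfinate give the allylic sulfone; the tertiary C17 hydroxyl does not react.

Step 23
Reactants: 32 (3S,4R,6R)-4-[(3E)-5-(tert-butyldiphenylsilyloxy)-3-methylpent-3-en-1-yl]-6-[(2S,5E)-2-hydroxy-6-methyl-7-(phenylsulfonyl)hept-5-en-2-yl]-3-methyloxan-2-one
Product: 33 (3S,4R,6R)-4-[(3E)-5-hydroxy-3-methylpent-3-en-1-yl]-6-[(2S,5E)-2-hydroxy-6-methyl-7-(phenylsulfonyl)hept-5-en-2-yl]-3-methyloxan-2-one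
Conditions: TBAF, AcOH, THF, rt
Reagents that add atoms: none
Why: Fluoride desilylation, buffered with acetic acid so that neither the lactone nor the acidic allylic sulfone is disturbed.

Step 24
Reactants: 33 (3S,4R,6R)-4-[(3E)-5-hydroxy-3-methylpent-3-en-1-yl]-6-[(2S,5E)-2-hydroxy-6-methyl-7-(phenylsulfonyl)hept-5-en-2-yl]-3-methyloxan-2-one
Product: 34 (3S,4R,6R)-4-{2-[(2S,3S)-3-(hydroxymethyl)-2-methyloxiran-2-yl]ethyl}-6-[(2S,5E)-2-hydroxy-6-methyl-7-(phenylsulfonyl)hept-5-en-2-yl]-3-methyloxan-2-one
Conditions: Ti(OiPr)4 (20 mol%), L-(+)-diethyl tartrate (24 mol%), t-BuOOH (anhydrous), 4 Å MS, CH2Cl2, −20 °C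
Reagents that add atoms: tert-butyl hydroperoxide, CC(C)(C)OO
Why: Sharpless asymmetric epoxidation of the geraniol-type allylic alcohol; the L-tartrate should give 9S,10S. The other alkene has no allylic hydroxyl and is deactivated by the sulfone.

Step 25
Reactants: 34 (3S,4R,6R)-4-{2-[(2S,3S)-3-(hydroxymethyl)-2-methyloxiran-2-yl]ethyl}-6-[(2S,5E)-2-hydroxy-6-methyl-7-(phenylsulfonyl)hept-5-en-2-yl]-3-methyloxan-2-one
Product: 35 (3S,4R,6R)-6-[(2S,5E)-2-hydroxy-6-methyl-7-(phenylsulfonyl)hept-5-en-2-yl]-4-{2-[(2S,3R)-3-(iodomethyl)-2-methyloxiran-2-yl]ethyl}-3-methyloxan-2-one (same geometry at C10; the descriptor changes because iodine outranks oxygen)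
Conditions: I2, PPh3, imidazole, CH2Cl2, 0 °C
Reagents that add atoms: iodine, II
Why: Appel-type iodination of the primary epoxy alcohol under imidazole buffering; the tertiary alcohol and the epoxide should be left alone.

Step 26
Reactants: 35 (3S,4R,6R)-6-[(2S,5E)-2-hydroxy-6-methyl-7-(phenylsulfonyl)hept-5-en-2-yl]-4-{2-[(2S,3R)-3-(iodomethyl)-2-methyloxiran-2-yl]ethyl}-3-methyloxan-2-one
Product: 36 macrocyclic sulfone: (2S,4R,6R,9S,10S,17S,13E)-9,10-epoxy-17-hydroxy-12-(phenylsulfonyl) 14-membered lactone (target numbering; epimers at C12)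
Conditions: LiHMDS (2.05 equiv), THF/HMPA, 2 mM, −78 → −20 °C
Reagents that add atoms: none
Why: Intramolecular SN2 alkylation of the allylic sulfone carbanion at the primary iodide forms C11–C12 and the 14-membered ring. One equivalent of base is taken by the hydroxyl, and the second deprotonates the sulfone, which is several pK units more acidic than the lactone α-position.

Step 27
Reactants: 36 macrocyclic sulfone
Product: 37 (2S,4R,6R,9S,10S,17S,13E)-9,10-epoxy-17-hydroxy 14-membered lactone (the ene precursor)
Conditions: Na(Hg) (5%), Na2HPO4, MeOH/THF, −20 °C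
Reagents that add atoms: none
Why: Reductive desulfonylation by electron transfer; the buffer keeps the medium mild enough for the lactone and the epoxide, which is not β to the carbanion and so cannot be eliminated.

Step 28
Reactants: 37 (2S,4R,6R,9S,10S,17S,13E)-9,10-epoxy-17-hydroxy 14-membered lactone
Product: 38 the target, (2S,4R,6R,9S,10S,13S,17S,14E)-9,10-epoxy-13-hydroperoxy-17-hydroxy 14-membered lactone
Conditions: O2, visible light, methylene blue (cat.), CH2Cl2, 0 °C
Reagents that add atoms: oxygen, O=O
Why: Schenck ene reaction: singlet oxygen adds to C13 on the more crowded side of the alkene and takes a hydrogen from C15, moving the double bond to C14=C15 (E). The C13 configuration is set by attack on the outer face of the ring alkene.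

## Compound list

1 | geraniol | CC(C)=CCC/C(C)=C/CO | starting material
2 | geranyl acetate | CC(C)=CCC/C(C)=C/COC(C)=O | intermediate
3 | (2E,6E)-8-hydroxy-3,7-dimethylocta-2,6-dien-1-yl acetate | OC/C(C)=C/CC/C(C)=C/COC(C)=O | intermediate
4 | (2E,6E)-8-(tert-butyldimethylsilyloxy)-3,7-dimethylocta-2,6-dien-1-yl acetate | CC(=O)OC/C=C(\C)CC/C=C(\C)CO[Si](C)(C)C(C)(C)C | intermediate
5 | (2E,6E)-8-(tert-butyldimethylsilyloxy)-3,7-dimethylocta-2,6-dien-1-ol | OC/C=C(\C)CC/C=C(\C)CO[Si](C)(C)C(C)(C)C | intermediate
6 | (2R,3R)-epoxy alcohol | OC[C@H]1O[C@]1(C)CC/C=C(\C)CO[Si](C)(C)C(C)(C)C | intermediate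
7 | (2R,3S)-3-benzoyloxy 1,2-diol | OC[C@@H](O)[C@@](C)(OC(=O)c1ccccc1)CC/C=C(\C)CO[Si](C)(C)C(C)(C)C | intermediate
8 | C17-benzoyloxy C4 aldehyde (S) | O=C[C@@](C)(OC(=O)c1ccccc1)CC/C=C(\C)CO[Si](C)(C)C(C)(C)C | intermediate
9 | methyl 2-methyl-3-oxobutanoate | COC(=O)C(C)C(C)=O | starting material
10 | methyl (2E)-3-methoxy-2-methylbut-2-enoate | COC(=O)/C(C)=C(\C)OC | intermediate
11 | 1,3-dimethoxy-2-methyl-1-(trimethylsilyloxy)buta-1,3-diene | C=C(OC)C(C)=C(OC)O[Si](C)(C)C | intermediate
12 | methyl (2E,5R,6S,9E)-6-(benzoyloxy)-11-(tert-butyldimethylsilyloxy)-3-methoxy-2,6,10-trimethyl-5-(trimethylsilyloxy)undeca-2,9-dienoate (formed in the flask, step 10) | COC(=O)/C(C)=C(/OC)C[C@@H](O[Si](C)(C)C)[C@@](C)(OC(=O)c1ccccc1)CC/C=C(\C)CO[Si](C)(C)C(C)(C)C | intermediate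
13 | 6-substituted 4-methoxy-3-methyl-5,6-dihydropyran-2-one (4R,17S) | CC1=C(OC)C[C@@H](OC1=O)[C@@](C)(OC(=O)c2ccccc2)CC/C=C(\C)CO[Si](C)(C)C(C)(C)C | intermediate
14 | β-keto lactone (4-hydroxy enol form) | CC1=C(O)C[C@@H](OC1=O)[C@@](C)(OC(=O)c2ccccc2)CC/C=C(\C)CO[Si](C)(C)C(C)(C)C | intermediate
15 | enol triflate | CC1=C(OS(=O)(=O)C(F)(F)F)C[C@@H](OC1=O)[C@@](C)(OC(=O)c2ccccc2)CC/C=C(\C)CO[Si](C)(C)C(C)(C)C | intermediate
16 | but-3-yn-1-ol | C#CCCO | starting material
17 | (but-3-yn-1-yloxy)(tert-butyl)dimethylsilane | C#CCCO[Si](C)(C)C(C)(C)C | intermediate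
18 | [(1E)-4-(tert-butyldimethylsilyloxy)-2-methylbut-1-en-1-yl]dimethylalane (formed in the flask, step 14) | C[Al](C)/C=C(\C)CCO[Si](C)(C)C(C)(C)C | intermediate
19 | (2E)-5-(tert-butyldimethylsilyloxy)-3-methylpent-2-en-1-ol | OC/C=C(\C)CCO[Si](C)(C)C(C)(C)C | intermediate
20 | (2E)-5-(tert-butyldimethylsilyloxy)-1-(tert-butyldiphenylsilyloxy)-3-methylpent-2-ene | CC(C)(C)[Si](OC/C=C(\C)CCO[Si](C)(C)C(C)(C)C)(c1ccccc1)c1ccccc1 | intermediate
21 | (3E)-5-(tert-butyldiphenylsilyloxy)-3-methylpent-3-en-1-ol | OCC/C(C)=C/CO[Si](c1ccccc1)(c1ccccc1)C(C)(C)C | intermediate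
22 | [(2E)-5-bromo-3-methylpent-2-en-1-yl]oxy(tert-butyl)diphenylsilane | BrCC/C(C)=C/CO[Si](c1ccccc1)(c1ccccc1)C(C)(C)C | intermediate
23 | [(3E)-5-(tert-butyldiphenylsilyloxy)-3-methylpent-3-en-1-yl]magnesium bromide (formed in the flask, step 18) | Br[Mg]CC/C(C)=C/CO[Si](c1ccccc1)(c1ccccc1)C(C)(C)C | intermediate
24 | 4-alkyl-3-methyl-5,6-dihydropyran-2-one (coupled unsaturated lactone) | CC1=C(CC/C(C)=C/CO[Si](c3ccccc3)(c3ccccc3)C(C)(C)C)C[C@@H](OC1=O)[C@@](C)(OC(=O)c2ccccc2)CC/C=C(\C)CO[Si](C)(C)C(C)(C)C | intermediate
25 | saturated lactone, C2 epimer (2R,4R,6R,17S; formed in the flask, step 19) | C[C@H]1C(=O)O[C@H](C[C@H]1CC/C(C)=C/CO[Si](c2ccccc2)(c2ccccc2)C(C)(C)C)[C@@](C)(OC(=O)c2ccccc2)CC/C=C(\C)CO[Si](C)(C)C(C)(C)C | intermediate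
26 | saturated lactone benzoate (2S,4R,6R,17S) | C[C@@H]1C(=O)O[C@H](C[C@H]1CC/C(C)=C/CO[Si](c2ccccc2)(c2ccccc2)C(C)(C)C)[C@@](C)(OC(=O)c2ccccc2)CC/C=C(\C)CO[Si](C)(C)C(C)(C)C | intermediate
27 | methyl (2S,3R,5R,6S,9E)-11-(tert-butyldimethylsilyloxy)-3-[(3E)-5-(tert-butyldiphenylsilyloxy)-3-methylpent-3-en-1-yl]-5,6-dihydroxy-2,6,10-trimethylundec-9-enoate (formed in the flask, step 20) | COC(=O)[C@@H](C)[C@H](CC/C(C)=C/CO[Si](c1ccccc1)(c1ccccc1)C(C)(C)C)C[C@@H](O)[C@@](C)(O)CC/C=C(\C)CO[Si](C)(C)C(C)(C)C | intermediate
28 | hydroxy lactone (C17–OH free, C12–OTBS, C11–OTBDPS) | C[C@@H]1C(=O)O[C@H](C[C@H]1CC/C(C)=C/CO[Si](c2ccccc2)(c2ccccc2)C(C)(C)C)[C@@](C)(O)CC/C=C(\C)CO[Si](C)(C)C(C)(C)C | intermediate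
29 | diol lactone (C12–OH, C17–OH) | C[C@@H]1C(=O)O[C@H](C[C@H]1CC/C(C)=C/CO[Si](c2ccccc2)(c2ccccc2)C(C)(C)C)[C@@](C)(O)CC/C=C(\C)CO | intermediate
30 | C12 allylic mesylate (formed in the flask, step 22) | C[C@@H]1C(=O)O[C@H](C[C@H]1CC/C(C)=C/CO[Si](c2ccccc2)(c2ccccc2)C(C)(C)C)[C@@](C)(O)CC/C=C(\C)COS(C)(=O)=O | intermediate
31 | C12 allylic bromide (formed in the flask, step 22) | C[C@@H]1C(=O)O[C@H](C[C@H]1CC/C(C)=C/CO[Si](c2ccccc2)(c2ccccc2)C(C)(C)C)[C@@](C)(O)CC/C=C(\C)CBr | intermediate
32 | C12 allylic phenyl sulfone | C[C@@H]1C(=O)O[C@H](C[C@H]1CC/C(C)=C/CO[Si](c2ccccc2)(c2ccccc2)C(C)(C)C)[C@@](C)(O)CC/C=C(\C)CS(=O)(=O)c2ccccc2 | intermediate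
33 | C11 allylic alcohol sulfone | C[C@@H]1C(=O)O[C@H](C[C@H]1CC/C(C)=C/CO)[C@@](C)(O)CC/C=C(\C)CS(=O)(=O)c2ccccc2 | intermediate
34 | (9S,10S)-epoxy alcohol sulfone | C[C@@H]1C(=O)O[C@H](C[C@H]1CC[C@]2(C)O[C@H]2CO)[C@@](C)(O)CC/C=C(\C)CS(=O)(=O)c2ccccc2 | intermediate
35 | epoxy iodide sulfone | C[C@@H]1C(=O)O[C@H](C[C@H]1CC[C@]2(C)O[C@H]2CI)[C@@](C)(O)CC/C=C(\C)CS(=O)(=O)c2ccccc2 | intermediate
36 | macrocyclic sulfone (epimers at C12) | C[C@@H]1C(=O)O[C@@H]2C[C@H]1CC[C@]1(C)O[C@H]1CC(S(=O)(=O)c1ccccc1)/C(C)=C/CC[C@]2(C)O | intermediate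
37 | 14-membered epoxy alkenyl hydroxy lactone (ene precursor) | C[C@@H]1C(=O)O[C@@H]2C[C@H]1CC[C@]1(C)O[C@H]1CC/C(C)=C/CC[C@]2(C)O | intermediate
38 | target hydroperoxide | C[C@@H]1C(=O)O[C@@H]2C[C@H]1CC[C@]1(C)O[C@H]1CC[C@](C)(OO)/C=C/C[C@]2(C)O | target

## Step count and least certain steps

Total: 28 steps. Longest linear sequence: 21 steps (steps 1–7, 10–12, 18–28). The diene (steps 8–9) and the C7–C11 bromide (steps 13–17) are side branches.

**Step 10 (key step).** The most likely failure is poor facial discrimination at the hindered, α-quaternary carbonyl, together with slow turnover that lets an uncatalysed addition compete. Benzoyl migration to the C4 oxygen during the acid lactonisation is a second risk. Fallback, from 8 and 9 back to 14: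
- 9 is silylated (TMSCl, Et3N) to methyl 2-methyl-3-(trimethylsilyloxy)but-2-enoate F1, then deprotonated and silylated again (LDA, TMSCl) to the more nucleophilic 1-methoxy-2-methyl-1,3-bis(trimethylsilyloxy)buta-1,3-diene F2.
- F2 adds to 8 in an open-chain vinylogous Mukaiyama aldol reaction under the same Ti(OiPr)4/(R)-BINOL catalyst, giving after acidic work-up the δ-hydroxy-β-keto ester F3.
- PPTS in warm toluene lactonises F3 to 14, so step 11 is not needed either.
- If catalyst control still fails, BF3·OEt2 promotes the addition and the C4 epimers, which are diastereomers, are separated at 14.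

**Step 11.** Iodide attack on the methyl of a vinylogous carbonate may be slow, and prolonged heating could start eliminative opening of the dihydropyranone or loss of the silyl ether. Fallback, from 9 and 8 back to 14:
- The methyl enol ether is replaced by an allyl enol ether. 9 with triallyl orthoformate and acid gives methyl 3-(allyloxy)-2-methylbut-2-enoate F4, and LDA/TMSCl gives 3-(allyloxy)-1-methoxy-2-methyl-1-(trimethylsilyloxy)buta-1,3-diene F5.
- The key step with 8 gives the 4-allyloxy lactone F6.
- Pd(PPh3)4 with morpholine cleaves the allyl group through a π-allylpalladium complex under neutral conditions, giving 14.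

**Step 19.** Hydride transfer to the tetrasubstituted β-carbon may stall, and C2 may equilibrate incompletely. Fallback, from 24 back to 26 without new compounds: reduction on a nickel boride surface (NiCl2·6H2O, NaBH4, MeOH, −20 °C), which delivers hydrogen syn to the less hindered face and gives 25; the same DBU treatment then gives 26.

**Step 26.** Intermolecular alkylation can compete with the entropically slow 14-membered closure. The carbanion may also attack the epoxide at C10, and any lactone enolate would close a seven-membered ring onto C11. Fallback, from 33 back to 36: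
- 33 is converted (MsCl, Et3N; LiBr) into the allylic bromide F7.
- The sulfone carbanion is cyclised onto this much more reactive allylic electrophile to give the macrocyclic diene sulfone F8.
- C9=C10 is then epoxidised by Shi epoxidation with the enantiomer of the fructose-derived ketone and KHSO5, giving 36. C13=C14 is deactivated by the neighbouring sulfonyl group.

**Step 27.** The allylic anion formed after loss of sulfinate may be protonated at C14, which moves the double bond to C12=C13 or scrambles its geometry. Methanolysis of the lactone is a lesser risk. Fallback, from 36 back to 37: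
- Bu3SnH/AIBN replaces the sulfonyl group by tin with allylic transposition, giving the C14 allylstannane F9.
- Protodestannylation with acetic acid transposes the alkene back and gives 37 with the double bond at C13=C14.

**Step 28.** Singlet oxygen may abstract hydrogen from the C13 methyl group instead of C15, which gives the exocyclic-methylene secondary hydroperoxide. The face selectivity at C13 depends only on the ring conformation. Fallback, a recycling loop from 37 back to 37:
- The regioisomeric hydroperoxide F10 is reduced with PPh3 to the allylic alcohol F11.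
- Mitsunobu reaction of F11 with 2-nitrobenzenesulfonylhydrazide gives an allylic diazene that loses nitrogen with 1,3-transposition and regenerates 37 for another pass.
- This loop recovers material lost to the wrong regiochemistry; it does not correct a wrong C13 face.

## Further compounds

F1 | step 10 | methyl 2-methyl-3-(trimethylsilyloxy)but-2-enoate | COC(=O)C(C)=C(C)O[Si](C)(C)C
F2 | step 10 | 1-methoxy-2-methyl-1,3-bis(trimethylsilyloxy)buta-1,3-diene | C=C(O[Si](C)(C)C)C(C)=C(OC)O[Si](C)(C)C
F3 | step 10 | methyl (5R,6S,9E)-6-(benzoyloxy)-11-(tert-butyldimethylsilyloxy)-5-hydroxy-2,6,10-trimethyl-3-oxoundec-9-enoate | COC(=O)C(C)C(=O)C[C@@H](O)[C@@](C)(OC(=O)c1ccccc1)CC/C=C(\C)CO[Si](C)(C)C(C)(C)C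
F4 | step 11 | methyl (2E)-3-(allyloxy)-2-methylbut-2-enoate | COC(=O)/C(C)=C(\C)OCC=C
F5 | step 11 | 3-(allyloxy)-1-methoxy-2-methyl-1-(trimethylsilyloxy)buta-1,3-diene | C=C(OCC=C)C(C)=C(OC)O[Si](C)(C)C
F6 | step 11 | 4-allyloxy analogue of 13 | CC1=C(OCC=C)C[C@@H](OC1=O)[C@@](C)(OC(=O)c2ccccc2)CC/C=C(\C)CO[Si](C)(C)C(C)(C)C
F0 | step 19 | none | none
F7 | step 26 | C11 allylic bromide sulfone | C[C@@H]1C(=O)O[C@H](C[C@H]1CC/C(C)=C/CBr)[C@@](C)(O)CC/C=C(\C)CS(=O)(=O)c2ccccc2
F8 | step 26 | macrocyclic 9E,13E-diene sulfone (epimers at C12) | C[C@@H]1C(=O)O[C@@H]2C[C@H]1CC/C(C)=C/CC(S(=O)(=O)c1ccccc1)/C(C)=C/CC[C@]2(C)O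
F9 | step 27 | macrocyclic C14 tributylstannane with C12=C13 alkene | C[C@@H]1C(=O)O[C@@H]2C[C@H]1CC[C@]1(C)O[C@H]1CC=C(C)C([Sn](CCCC)(CCCC)CCCC)CC[C@]2(C)O
F10 | step 28 | C14 hydroperoxide with exocyclic C13 methylene | C[C@@H]1C(=O)O[C@@H]2C[C@H]1CC[C@]1(C)O[C@H]1CCC(=C)C(OO)CC[C@]2(C)O
F11 | step 28 | C14 allylic alcohol with exocyclic C13 methylene | C[C@@H]1C(=O)O[C@@H]2C[C@H]1CC[C@]1(C)O[C@H]1CCC(=C)C(O)CC[C@]2(C)O
A1 | alternative 1 | 16-membered macrolactone with C5 iodide | C/C1=C\CC[C@]2(C)O[C@H]2CC/C(C)=C/CC[C@](C)(O)[C@@H](CI)OC1=O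
A2 | alternative 1 | 14-membered epoxy alkenyl hydroxy lactone (ene precursor) | C[C@@H]1C(=O)O[C@@H]2C[C@H]1CC[C@]1(C)O[C@H]1CC/C(C)=C/CC[C@]2(C)O
A3 | alternative 2 | bis-allylic diol ester | COC(=O)[C@@H](C)[C@@H](C/C=C(\C)CO)CC/C(C)=C/CO
A4 | alternative 2 | bis-epoxy diol ester | COC(=O)[C@@H](C)[C@@H](C[C@@H]1O[C@@]1(C)CO)CC[C@]1(C)O[C@H]1CO
A5 | alternative 3 | E thioenoate with C4/C17 acetonide | CCSC(=O)/C=C/C[C@H]1OC(C)(C)O[C@@]1(C)CC/C=C(\C)CO[Si](C)(C)C(C)(C)C
A6 | alternative 3 | C7–C11 Grignard reagent with PMB ether | Br[Mg]CC/C(C)=C/COCc1ccc(OC)cc1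
A7 | alternative 3 | C2-methyl C6-alkyl thioester | CCSC(=O)[C@@H](C)[C@H](CC/C(C)=C/COCc1ccc(OC)cc1)C[C@H]1OC(C)(C)O[C@@]1(C)CC/C=C(\C)CO[Si](C)(C)C(C)(C)C
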